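**Plan**

- Feature: in ring B (the benzoic acid ring: C1 carboxyl, C2 and C4 hydroxyl, C3 aroyloxy, C6 propyl) C3 lies between the two hydroxylated carbons. At the cyclohexane-1,3-dione oxidation level C3 is the carbon between two carbonyls and the only carbon nucleophile, so the depside oxygen can be delivered to it as an electrophile.
- Retrosynthesis: the acid is masked as a benzyl ester and ring B is taken back to the cyclohexane-1,3-dione. The C3–O bond is then cut to give the dione enolate and the symmetric diaroyl peroxide of ring A.
- The dione is cut at C1–C6 and C2–C3 (Michael–Claisen) into dibenzyl malonate and (E)-hept-3-en-2-one. The peroxide is cut at one acyl–O bond into the ring A peroxy acid and acid chloride, both traced through the aryl–carbonyl bond back to 5-propylresorcinol.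
- Forward: the ring A acid (O-methylation, Vilsmeier formylation, Pinnick oxidation) is converted to the chloride; part of it is turned into the peroxy acid, which is acylated by the rest to give the peroxide. The ring B carbocycle closes in the annulation, the two halves are joined through the C3–O bond, DDQ aromatizes ring B and hydrogenolysis frees the acid. Ring A is aromatic throughout.
- Stereochemistry: the target has no stereocentre. The centres of the saturated ring B intermediates arise without control and are erased on aromatization.

Key step: step 8

Remark: ring B is numbered as in the benzoic acid (C1 carries the carboxyl) at every stage. Compounds 11 to 15 are taken as racemic or as mixtures of enolisable diastereomers.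

**Route**

Step 1
Reactants: 1 5-propylbenzene-1,3-diol
Product: 2 1,3-dimethoxy-5-propylbenzene
Conditions: MeI (2.5 equiv), K2CO3, acetone, reflux
Reagents that add atoms: iodomethane, CI
Why: Williamson ether synthesis in which both phenoxides are O-methylated by the unhindered alkyl iodide under mild carbonate conditions that favour O- over C-alkylation.

Step 2
Reactants: 2 1,3-dimethoxy-5-propylbenzene
Product: 4 2,4-dimethoxy-6-propylbenzaldehyde, via iminium salt 3 (not isolated)
Conditions: POCl3 (1.2 equiv), DMF, 0 °C to 60 °C; then H2O, 0 °C to rt
Reagents that add atoms: N,N-dimethylformamide, CN(C)C=O; water, O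
Why: Vilsmeier–Haack formylation in which the chloroiminium electrophile attacks the ring carbon para to one methoxy and ortho to the other (next to the propyl group), the site known to be preferred over the carbon between the two methoxy groups in 5-alkylresorcinol dimethyl ethers, and water hydrolyses iminium salt 3 to the aldehyde.

Step 3
Reactants: 4 2,4-dimethoxy-6-propylbenzaldehyde
Product: 5 2,4-dimethoxy-6-propylbenzoic acid
Conditions: NaClO2, NaH2PO4, 2-methyl-2-butene (excess), t-BuOH/H2O, rt
Reagents that add atoms: sodium chlorite, [Na+].[O-]Cl=O
Why: Pinnick oxidation in which chlorous acid adds to the aldehyde and fragments to the acid, while the alkene scavenger traps the hypochlorous acid before it can chlorinate the electron-rich ring.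

Step 4
Reactants: 5 2,4-dimethoxy-6-propylbenzoic acid
Product: 6 2,4-dimethoxy-6-propylbenzoyl chloride
Conditions: (COCl)2 (1.3 equiv), DMF (cat.), CH2Cl2, 0 °C to rt; evaporate, use crude in two portions
Reagents that add atoms: oxalyl chloride, O=C(Cl)C(Cl)=O
Why: Standard DMF-catalysed acid chloride formation with only gaseous by-products, giving a di-ortho-substituted aroyl chloride that is slow to hydrolyse and can be handled crude.

Step 5
Reactants: 6 2,4-dimethoxy-6-propylbenzoyl chloride
Product: 7 2,4-dimethoxy-6-propylperoxybenzoic acid
Conditions: 30% aq. H2O2 (3 equiv), NaOH (2.2 equiv), MgSO4 (cat.), 1,4-dioxane/H2O, 0 to 10 °C; then cold 1 M H2SO4, extraction into Et2O, dried over Na2SO4, titrated and used at once as a cold solution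
Reagents that add atoms: hydrogen peroxide, OO
Why: Perhydrolysis of an acyl chloride with alkaline hydrogen peroxide, the standard preparation of aromatic peroxy acids, in which the excess hydroperoxide anion (an alpha-effect nucleophile) outcompetes hydroxide for the hindered chloride and also cleaves any diacyl peroxide formed back to the peroxycarboxylate.

Step 6
Reactants: 7 2,4-dimethoxy-6-propylperoxybenzoic acid; 6 2,4-dimethoxy-6-propylbenzoyl chloride
Product: 8 bis(2,4-dimethoxy-6-propylbenzoyl) peroxide
Conditions: pyridine (1.1 equiv, added last), Et2O/CH2Cl2, −20 °C to 0 °C, dark; cold aqueous wash, no heating, used at once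
Reagents that add atoms: none
Why: Acylation of the terminal oxygen of a peroxy acid by an acyl chloride with pyridine as acid scavenger, the standard preparation of diacyl peroxides from these two partners, run cold and in the dark because an electron-rich diaroyl peroxide is thermally and ionically labile.

Step 7
Reactants: 9 dibenzyl malonate; 10 (E)-hept-3-en-2-one
Product: 13 benzyl 2,4-dioxo-6-propylcyclohexane-1-carboxylate, via Michael adduct 11 (not isolated), via sodium enolate 12 (not isolated)
Conditions: NaOBn (1.1 equiv, in BnOH), THF, rt to 65 °C; then aq. HCl to pH 3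
Reagents that add atoms: none
Why: Tandem Michael addition–Claisen condensation in which the malonate anion adds to C4 of the enone, the methyl ketone enolate of adduct 11 closes onto one benzyl ester, and formation of the acidic dione enolate 12 drives the sequence, with benzyloxide as base making transesterification degenerate and the C1 and C6 centres formed without control.

Step 8
Reactants: 13 benzyl 2,4-dioxo-6-propylcyclohexane-1-carboxylate; 8 bis(2,4-dimethoxy-6-propylbenzoyl) peroxide
Product: 15 benzyl 3-[(2,4-dimethoxy-6-propylbenzoyl)oxy]-2,4-dioxo-6-propylcyclohexane-1-carboxylate, via potassium enolate 14 (not isolated)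
Conditions: KOt-Bu (1.0 equiv), THF, 0 °C; then 8 (1.05 equiv) in THF, 0 °C to rt, dark, under argon; dilute HCl work-up
Reagents that add atoms: none
Why: The potassium enolate 14 is a vinylogous carboxylate with its carbon electron density on C3, and it attacks one peroxide oxygen of 8 along the O–O axis in an SN2 displacement that expels 2,4-dimethoxy-6-propylbenzoate and forms the C3–O bond of the depside. The closest known reaction type is the alpha-benzoyloxylation of beta-diketone and beta-keto ester enolates with dibenzoyl peroxide. No ring is closed, and the new centre at C3 is uncontrolled and enolisable (15 should exist largely as its enol) and disappears on aromatization. Selectivity for C3 over the ester-bearing C1 follows from acidity, since one equivalent of base gives only the dione enolate, in which C1 is not a nucleophilic position. Attack at oxygen and not at the acyl carbon is favoured because the carbonyl of 8 is shielded by its ortho methoxy and ortho propyl groups while the peroxide oxygen lies one atom further out. A second acyloxylation would have to build a quaternary C3 carrying two bulky aroyloxy groups and should not compete, and the expelled acid 5 can be recovered and returned to step 4.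

Step 9
Reactants: 15 benzyl 3-[(2,4-dimethoxy-6-propylbenzoyl)oxy]-2,4-dioxo-6-propylcyclohexane-1-carboxylate
Product: 16 benzyl 3-[(2,4-dimethoxy-6-propylbenzoyl)oxy]-2,4-dihydroxy-6-propylbenzoate
Conditions: DDQ (1.1 equiv), 1,4-dioxane, 80 °C
Reagents that add atoms: none
Why: Dehydrogenative aromatization of a cyclohexane-1,3-dione by a high-potential quinone, in which DDQ abstracts hydride from the tertiary C6–H of the C1=C2 enol and proton loss with tautomerization gives the resorcinol ring, while both propyl groups lie meta to the donor oxygens of their rings and are not activated for benzylic oxidation, and the di-ortho-substituted aroyl group is too hindered to migrate to the new neighbouring hydroxyls.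

Step 10
Reactants: 16 benzyl 3-[(2,4-dimethoxy-6-propylbenzoyl)oxy]-2,4-dihydroxy-6-propylbenzoate
Product: 17 3-[(2,4-dimethoxy-6-propylbenzoyl)oxy]-2,4-dihydroxy-6-propylbenzoic acid (CNP0211929.0)
Conditions: H2 (1 atm), 10% Pd/C, EtOAc, rt
Reagents that add atoms: none
Why: Hydrogenolysis of the benzyl ester over Pd/C under neutral conditions at room temperature, which leaves the aryl ester, the methyl ethers and the phenols untouched and avoids the base or heat that would cleave the depside or decarboxylate the salicylic-type acid.

**Compound list**

1 | 5-propylbenzene-1,3-diol | CCCc1cc(O)cc(O)c1 | starting material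
2 | 1,3-dimethoxy-5-propylbenzene | CCCc1cc(OC)cc(OC)c1 | intermediate
3 | N-[(2,4-dimethoxy-6-propylphenyl)methylidene]-N-methylmethanaminium dichlorophosphate (not isolated) | CCCc1cc(OC)cc(OC)c1C=[N+](C)C.[O-]P(=O)(Cl)Cl | intermediate
4 | 2,4-dimethoxy-6-propylbenzaldehyde | CCCc1cc(OC)cc(OC)c1C=O | intermediate
5 | 2,4-dimethoxy-6-propylbenzoic acid | CCCc1cc(OC)cc(OC)c1C(=O)O | intermediate
6 | 2,4-dimethoxy-6-propylbenzoyl chloride | CCCc1cc(OC)cc(OC)c1C(=O)Cl | intermediate
7 | 2,4-dimethoxy-6-propylperoxybenzoic acid | CCCc1cc(OC)cc(OC)c1C(=O)OO | intermediate
8 | bis(2,4-dimethoxy-6-propylbenzoyl) peroxide | CCCc1cc(OC)cc(OC)c1C(=O)OOC(=O)c1c(CCC)cc(OC)cc1OC | intermediate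
9 | dibenzyl malonate | O=C(CC(=O)OCc1ccccc1)OCc1ccccc1 | starting material
10 | (E)-hept-3-en-2-one | CCC/C=C/C(C)=O | starting material
11 | dibenzyl 2-(2-oxoheptan-4-yl)propanedioate (racemic, not isolated) | CCCC(CC(C)=O)C(C(=O)OCc1ccccc1)C(=O)OCc1ccccc1 | intermediate
12 | sodium 6-[(benzyloxy)carbonyl]-3-oxo-5-propylcyclohex-1-en-1-olate (racemic, not isolated) | CCCC1CC(=O)C=C([O-])C1C(=O)OCc1ccccc1.[Na+] | intermediate
13 | benzyl 2,4-dioxo-6-propylcyclohexane-1-carboxylate (racemic, enolisable) | CCCC1CC(=O)CC(=O)C1C(=O)OCc1ccccc1 | intermediate
14 | potassium 6-[(benzyloxy)carbonyl]-3-oxo-5-propylcyclohex-1-en-1-olate (racemic, not isolated) | CCCC1CC(=O)C=C([O-])C1C(=O)OCc1ccccc1.[K+] | intermediate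
15 | benzyl 3-[(2,4-dimethoxy-6-propylbenzoyl)oxy]-2,4-dioxo-6-propylcyclohexane-1-carboxylate (mixture of enolisable stereoisomers) | CCCC1CC(=O)C(OC(=O)c2c(CCC)cc(OC)cc2OC)C(=O)C1C(=O)OCc1ccccc1 | intermediate
16 | benzyl 3-[(2,4-dimethoxy-6-propylbenzoyl)oxy]-2,4-dihydroxy-6-propylbenzoate | CCCc1cc(OC)cc(OC)c1C(=O)Oc1c(O)cc(CCC)c(C(=O)OCc2ccccc2)c1O | intermediate
17 | 3-[(2,4-dimethoxy-6-propylbenzoyl)oxy]-2,4-dihydroxy-6-propylbenzoic acid | CCCc1cc(OC)cc(OC)c1C(=O)Oc1c(O)cc(CCC)c(C(=O)O)c1O | target

**Step count and risks**

Total step count: 10. Longest linear sequence: 9 steps (steps 1 to 6, then 8 to 10); the dione branch is step 7 alone.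

Steps most likely to fail:

1. Step 8. Electron transfer from the enolate to the peroxide, or ionic decomposition of the electron-rich peroxide, may outrun the displacement at oxygen, so that the aroyloxy group is not transferred to C3. The fallback sets out from dione 13 and comes back at 15. Regitz diazo transfer with 4-acetamidobenzenesulfonyl azide and Et3N in MeCN should give benzyl 3-diazo-2,4-dioxo-6-propylcyclohexane-1-carboxylate F1, since only C3 carries the two acidic hydrogens the transfer needs. Decomposition of F1 with catalytic Rh2(OAc)4 in CH2Cl2 in the presence of acid 5 should then insert the carbenoid into the carboxylic O–H bond, a known route to 2-acyloxy-1,3-diones, and give 15 without any peroxide.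

2. Step 9. Hydride abstraction from the enolised acyloxy dione may be slow, and oxidative degradation of the product phenol or acyl migration may then compete. The fallback sets out from 15 and comes back at 16. Double deprotonation with LiN(i-Pr)2 (2.1 equiv) in THF at −78 °C should give the dianion, which PhSeBr should selenenylate at the more basic C1 to give benzyl 3-[(2,4-dimethoxy-6-propylbenzoyl)oxy]-2,4-dioxo-1-(phenylselanyl)-6-propylcyclohexane-1-carboxylate F2. Oxidation with H2O2 in CH2Cl2/pyridine at 0 °C should give benzyl 1-(benzeneseleninyl)-3-[(2,4-dimethoxy-6-propylbenzoyl)oxy]-2,4-dioxo-6-propylcyclohexane-1-carboxylate F3, which is not isolated. Syn elimination toward C6–H and tautomerization of the resulting enedione then give 16.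

3. Step 5. Hydrolysis of the hindered acid chloride may outpace perhydrolysis, and the electron-rich peroxy acid may decompose in the alkaline medium or oxidise its own ring during isolation. The fallback sets out from acid 5 (bypassing 6 and the isolation of 7) and comes back at 8. Carbodiimide coupling with DCC (1 equiv per acid) and H2O2 (0.5 equiv) in Et2O/CH2Cl2 at 0 °C should proceed through O-(2,4-dimethoxy-6-propylbenzoyl)-N,N'-dicyclohexylisourea F4, which is not isolated. F4 acylates hydrogen peroxide to peroxy acid 7, which is acylated at once by a second molecule of F4 in a nearly water-free, base-free medium. The urea is filtered off cold and the filtrate is used directly in step 8.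

**Further compounds**

F1 | step 8 | benzyl 3-diazo-2,4-dioxo-6-propylcyclohexane-1-carboxylate | CCCC1CC(=O)C(=[N+]=[N-])C(=O)C1C(=O)OCc1ccccc1
F2 | step 9 | benzyl 3-[(2,4-dimethoxy-6-propylbenzoyl)oxy]-2,4-dioxo-1-(phenylselanyl)-6-propylcyclohexane-1-carboxylate | CCCC1CC(=O)C(OC(=O)c2c(CCC)cc(OC)cc2OC)C(=O)C1([Se]c3ccccc3)C(=O)OCc4ccccc4
F3 | step 9 | benzyl 1-(benzeneseleninyl)-3-[(2,4-dimethoxy-6-propylbenzoyl)oxy]-2,4-dioxo-6-propylcyclohexane-1-carboxylate | CCCC1CC(=O)C(OC(=O)c2c(CCC)cc(OC)cc2OC)C(=O)C1([Se](=O)c3ccccc3)C(=O)OCc4ccccc4
F4 | step 5 | O-(2,4-dimethoxy-6-propylbenzoyl)-N,N'-dicyclohexylisourea | CCCc1cc(OC)cc(OC)c1C(=O)OC(=NC2CCCCC2)NC3CCCCC3
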